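The route rests on disconnecting the C7c–C8c bond of the indane ring (C7c: the indane CH bearing a 4-hydroxyphenyl group; C8c: its neighbour, shared with the eight-membered ring and benzylic to the benzofuran benzene ring). The key step generates a diaryl (donor/donor) rhodium carbene at C7c, attached to the resorcinol ring that becomes the indane benzo ring, and lets it insert into one benzylic C8c–H bond of the complete dihydrobenzofuran-fused eight-membered ring. This closes the indane and sets C7c and C8c at once, exploiting the cis relationship of H7c and H8c. The precursor is a hindered diaryl ketone hydrazone; all three resorcinol rings derive from 2-bromo-4,6-dimethoxybenzaldehyde.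

Key step: step 15

Labels: units a, b and c are numbered as in stilbene oligomers. C7 is the CH carrying a 4-oxyphenyl ring, C8 its neighbour, C9–C14 the resorcinol ring (C9 on C8); ring A, B, C is the resorcinol ring of unit a, b, c. Inter-unit bonds: C8a–C8c and C7c–C10a (indane), C7a–C10b and C8b–C10c (eight-membered ring), C7b–O–C11c (dihydrofuran). The target is (7aR,8aR,7bR,8bR,7cR,8cS).

Assumption: Rh2(R-PTAD)4 (dirhodium tetrakis[(R)-(1-adamantyl)(phthalimido)acetate]) and the (R,R)-diene ligand are taken to be the catalyst enantiomers that give the configurations drawn; if the sense of induction is opposite, the mirror-image catalyst is used.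

Step 1
Reactants: 1 2-bromo-4,6-dimethoxybenzaldehyde
Product: 2 2-bromo-6-hydroxy-4-methoxybenzaldehyde
Conditions: BCl3 (1.2 equiv), CH2Cl2, −78 → 0 °C; aqueous work-up
Reagents that add atoms: none
Why: BCl3 chelates between the aldehyde oxygen and the ortho methoxy group, so only that ether should be cleaved (chelation-controlled Lewis-acid demethylation) and the para methoxy group stays.

Step 2
Reactants: 2 2-bromo-6-hydroxy-4-methoxybenzaldehyde; 3 4-methoxybenzyl chloride
Product: 4 2-bromo-4-methoxy-6-[(4-methoxybenzyl)oxy]benzaldehyde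
Conditions: K2CO3, KI (cat.), DMF, 50 °C
Reagents that add atoms: none
Why: Williamson ether synthesis on the phenoxide; the benzylic CH2 introduced here is the later C7b and its ring the later C7b aryl group.

Step 3
Reactants: 1 2-bromo-4,6-dimethoxybenzaldehyde
Product: 5 2-(2-bromo-4,6-dimethoxyphenyl)-1,3-dioxolane
Conditions: HOCH2CH2OH, TsOH (cat.), toluene, reflux (Dean–Stark)
Reagents that add atoms: ethylene glycol OCCO
Why: acid-catalysed acetalisation masks the aldehyde (the later C7a) against the organolithium step.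

Step 4
Reactants: 5 2-(2-bromo-4,6-dimethoxyphenyl)-1,3-dioxolane; 4 2-bromo-4-methoxy-6-[(4-methoxybenzyl)oxy]benzaldehyde
Product: 6 [2-bromo-4-methoxy-6-(4-methoxybenzyloxy)phenyl][2-(1,3-dioxolan-2-yl)-3,5-dimethoxyphenyl]methanol (racemic)
Conditions: 5, n-BuLi, THF, −78 °C; then 4, −78 → −40 °C; aq. NH4Cl
Reagents that add atoms: none
Why: bromine–lithium exchange on 5 then 1,2-addition; the aryllithium should add to the aldehyde at −78 °C far faster than it exchanges with the aryl bromide of 4, forming the C8b–C9b bond.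

Step 5
Reactants: 6 the diarylmethanol
Product: 7 [2-bromo-4-methoxy-6-(4-methoxybenzyloxy)phenyl][2-(1,3-dioxolan-2-yl)-3,5-dimethoxyphenyl]methanone
Conditions: Dess–Martin periodinane, NaHCO3, CH2Cl2, rt
Reagents that add atoms: none
Why: Dess–Martin oxidation of a benzhydrol under neutral conditions that leave the dioxolane and the benzyl ether intact.

Step 6
Reactants: 7 the diaryl ketone
Product: 9 hydrazone of ketone 7, via N-silyl hydrazone 8 (not isolated)
Conditions: TBSNHNHTBS, Sc(OTf)3 (1 mol%), CHCl3, 60 → 100 °C; then TBAF, THF, 0 °C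
Reagents that add atoms: 1,2-bis(tert-butyldimethylsilyl)hydrazine CC(C)(C)[Si](C)(C)NN[Si](C)(C)C(C)(C)C
Why: Sc(OTf)3-catalysed condensation with the bis-silyl hydrazine (Myers N-silylhydrazone formation) should overcome the hindrance of the tri-ortho-substituted benzophenone under anhydrous conditions that spare the acetal, and fluoride then frees the hydrazone.

Step 7
Reactants: 9 hydrazone of ketone 7
Product: 11 (2S,3R)-4-bromo-3-[2-(1,3-dioxolan-2-yl)-3,5-dimethoxyphenyl]-6-methoxy-2-(4-methoxyphenyl)-2,3-dihydro-1-benzofuran (2,3-cis), via diaryldiazomethane 10 (not isolated)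
Conditions: MnO2, CH2Cl2, 0 °C; filter; Rh2(R-PTAD)4 (1 mol%), CH2Cl2, 0 °C → rt
Reagents that add atoms: none
Why: dirhodium donor/donor carbene 1,5 C–H insertion into the benzylic OCH2Ar bond (known benzodihydrofuran synthesis) is cis-selective and should set C8b (R) under catalyst control; C7b is formed S and is corrected in step 8.

Step 8
Reactants: 11 the cis-dihydrobenzofuran bromide; 12 tributyl(1-ethoxyvinyl)stannane
Product: 14 2-[(2R,3R)-4-acetyl-6-methoxy-2-(4-methoxyphenyl)-2,3-dihydro-1-benzofuran-3-yl]-4,6-dimethoxybenzaldehyde (2,3-trans), via enol ether 13 (not isolated)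
Conditions: Pd(PPh3)4 (5 mol%), toluene, 100 °C; then TFA, CH2Cl2/H2O, rt
Reagents that add atoms: water O
Why: Stille coupling installs the masked acetyl group (C8c and C8a); aqueous acid then hydrolyses enol ether and dioxolane and should equilibrate C7b, through reversible ionisation of the benzylic C7b–O bond, to the more stable 2,3-trans isomer while C8b is untouched.

Step 9
Reactants: 14 the trans keto aldehyde
Product: 15 (7bR,8bR)-eight-ring (Z)-enone: C8c ketone conjugated to C8a=C7a between ring C and ring B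
Conditions: KOH, MeOH/THF (0.002 M), rt → 40 °C
Reagents that add atoms: none
Why: intramolecular Claisen–Schmidt aldol condensation between the only enolisable ketone and the non-enolisable aldehyde, both held on neighbouring ortho positions of the diarylmethine C8b; the ring enforces the cis alkene.

Step 10
Reactants: 15 the enone; 16 4-methoxyphenylboronic acid
Product: 17 (7aR,7bR,8bR)-C8c ketone bearing 4-methoxyphenyl on C7a
Conditions: [RhCl(C2H4)2]2 (2.5 mol%), (R,R)-2,5-diphenylbicyclo[2.2.2]octa-2,5-diene, KOH, dioxane/H2O, 50 °C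
Reagents that add atoms: none
Why: Hayashi–Miyaura rhodium-catalysed asymmetric 1,4-addition; the chiral diene should set C7a (R), the aryl group arriving on the enone face remote from the dihydrofuran ring (ligand and substrate bias matched).

Step 11
Reactants: 1 2-bromo-4,6-dimethoxybenzaldehyde
Product: 19 2-bromo-4,6-dimethoxybenzonitrile, via aldoxime 18 (not isolated)
Conditions: NH2OH·HCl, DMSO, 100 °C
Reagents that add atoms: hydroxylamine hydrochloride NO.Cl
Why: oxime formation and thermal dehydration in DMSO (one-pot aldehyde-to-nitrile conversion), which is easy for a 2,6-disubstituted benzaldoxime.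

Step 12
Reactants: 17 the C7a-arylated ketone; 19 2-bromo-4,6-dimethoxybenzonitrile
Product: 20 (7aR,8aR,7bR,8bR)-C8c ketone bearing 2-cyano-3,5-dimethoxyphenyl (ring A) on C8a
Conditions: Pd2(dba)3 (2.5 mol%), XPhos, K3PO4, toluene, 90 °C
Reagents that add atoms: none
Why: palladium-catalysed ketone α-arylation (Buchwald–Hartwig type) at the only enolisable position; C8a lies α to the ketone and should equilibrate through the enolate to the trans arrangement of the aryl groups on C8a and C7a.

Step 13
Reactants: 20 the α-aryl ketone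
Product: 22 (7aR,8aR,7bR,8bR)-ring A nitrile having C8c as CH2, via tosylhydrazone 21 (not isolated)
Conditions: TsNHNH2, PPTS (cat.), toluene, 80 °C; then catecholborane, CHCl3, 0 °C; NaOAc·3H2O, 60 °C
Reagents that add atoms: none
Why: Caglioti–Kabalka deoxygenation (tosylhydrazone, then catecholborane) removes the ketone oxygen under near-neutral conditions that spare the nitrile and avoid base-induced opening of the dihydrobenzofuran; C8a stays in its preferred trans arrangement.

Step 14
Reactants: 22 the nitrile; 23 4-methoxyphenylmagnesium bromide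
Product: 25 hydrazone of the C7c diaryl ketone (C7c bonded to C10a of ring A and to 4-methoxyphenyl), via ketimine 24 (not isolated)
Conditions: CuBr·SMe2 (5 mol%), THF/toluene, 70 °C; MeOH; then N2H4·H2O, AcOH, EtOH, 80 °C
Reagents that add atoms: hydrazine hydrate NN.O
Why: copper-catalysed Grignard addition to the di-ortho-substituted nitrile stops at the N–H ketimine, which should exchange with hydrazine (transimination) more readily than a hindered ketone would condense.

Step 15
Reactants: 25 the C7c hydrazone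
Product: 27 octa-O-methyl derivative of the target, via diazo compound 26 (not isolated)
Conditions: MnO2, CH2Cl2, 0 °C; filter; Rh2(R-PTAD)4 (2 mol%), CH2Cl2, −20 °C → rt
Reagents that add atoms: none
Why: MnO2 dehydrogenates the hydrazone to diaryldiazomethane 26, which loses N2 on the dirhodium catalyst to give a donor/donor carbene at C7c; hydride transfer from C8c through a six-membered transition state and collapse of the zwitterion form the C7c–C8c bond. The closest known reaction type is the dirhodium-catalysed 1,5 C–H insertion of diaryl carbenes from 2-alkylbenzophenone hydrazones, which gives 1,2-cis-indanes and cis-2,3-diaryldihydrobenzofurans. The indane closes in the 1,5-insertion mode (five-membered ring through C7c, C10a, C9a, C8a and C8c). C7c should be set by the intrinsic cis preference of this insertion (its aryl group cis to ring C on C8c, so H7c cis to H8c), and C8c by which diastereotopic hydrogen is replaced: replacing the one cis to H8a leaves H8c trans to H8a (trans ring fusion), and this C–H bond and the C8a–aryl bond are both pseudo-equatorial on the eight-membered ring, with the catalyst enantiomer chosen to match. The step needs site selectivity for the C8c methylene over the C7a–H methine and the ortho OCH3 group: C8c–H2 is the only unhindered secondary benzylic 1,5 C–H, whereas C7a–H is a tertiary diarylmethine shielded by its anisyl group and the ortho-disubstituted ring B (insertion there would have to build a quaternary carbon beside the carbene carbon), and the OCH3 hydrogens are primary. The four existing stereocentres are untouched under these neutral conditions.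

Step 16
Reactants: 27 octa-O-methyl derivative of the target
Product: 28 target
Conditions: BBr3 (20 equiv), CH2Cl2, −78 °C → rt; then MeOH/H2O
Reagents that add atoms: none
Why: Lewis-acid cleavage of the eight aryl methyl ethers with BBr3; any opening of the benzylic C7b–O bond is reversible and should return the trans dihydrobenzofuran, and no carbon stereocentre is otherwise labile.

Compound list
1 | 2-bromo-4,6-dimethoxybenzaldehyde | COc1cc(Br)c(C=O)c(OC)c1 | starting material
2 | 2-bromo-6-hydroxy-4-methoxybenzaldehyde | COc1cc(O)c(C=O)c(Br)c1 | intermediate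
3 | 4-methoxybenzyl chloride | COc1ccc(CCl)cc1 | starting material
4 | 2-bromo-4-methoxy-6-[(4-methoxybenzyl)oxy]benzaldehyde | COc1ccc(COc2cc(OC)cc(Br)c2C=O)cc1 | intermediate
5 | 2-(2-bromo-4,6-dimethoxyphenyl)-1,3-dioxolane | COc1cc(Br)c(C2OCCO2)c(OC)c1 | intermediate
6 | [2-bromo-4-methoxy-6-(4-methoxybenzyloxy)phenyl][2-(1,3-dioxolan-2-yl)-3,5-dimethoxyphenyl]methanol (racemic) | COc1ccc(COc2cc(OC)cc(Br)c2C(O)c2cc(OC)cc(OC)c2C2OCCO2)cc1 | intermediate
7 | [2-bromo-4-methoxy-6-(4-methoxybenzyloxy)phenyl][2-(1,3-dioxolan-2-yl)-3,5-dimethoxyphenyl]methanone | COc1ccc(COc2cc(OC)cc(Br)c2C(=O)c2cc(OC)cc(OC)c2C2OCCO2)cc1 | intermediate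
8 | N-(tert-butyldimethylsilyl)hydrazone of 7 | COc1ccc(COc2cc(OC)cc(Br)c2C(=NN[Si](C)(C)C(C)(C)C)c2cc(OC)cc(OC)c2C2OCCO2)cc1 | intermediate
9 | hydrazone of 7 | COc1ccc(COc2cc(OC)cc(Br)c2C(=NN)c2cc(OC)cc(OC)c2C2OCCO2)cc1 | intermediate
10 | diaryldiazomethane from 9 | COc1ccc(COc2cc(OC)cc(Br)c2C(=[N+]=[N-])c2cc(OC)cc(OC)c2C2OCCO2)cc1 | intermediate
11 | (2S,3R)-4-bromo-3-[2-(1,3-dioxolan-2-yl)-3,5-dimethoxyphenyl]-6-methoxy-2-(4-methoxyphenyl)-2,3-dihydro-1-benzofuran (cis) | COc1cc(OC)c(C2OCCO2)c(c1)[C@@H]1c2c(Br)cc(OC)cc2O[C@@H]1c1ccc(OC)cc1 | intermediate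
12 | tributyl(1-ethoxyvinyl)stannane | CCCC[Sn](CCCC)(CCCC)C(=C)OCC | starting material
13 | (2S,3R)-3-[2-(1,3-dioxolan-2-yl)-3,5-dimethoxyphenyl]-4-(1-ethoxyvinyl)-6-methoxy-2-(4-methoxyphenyl)-2,3-dihydro-1-benzofuran (cis) | COc1cc(OC)c(C2OCCO2)c(c1)[C@@H]1c2c(C(=C)OCC)cc(OC)cc2O[C@@H]1c1ccc(OC)cc1 | intermediate
14 | 2-[(2R,3R)-4-acetyl-6-methoxy-2-(4-methoxyphenyl)-2,3-dihydro-1-benzofuran-3-yl]-4,6-dimethoxybenzaldehyde (trans) | COc1cc(OC)c(C=O)c(c1)[C@@H]1c2c(C(C)=O)cc(OC)cc2O[C@H]1c1ccc(OC)cc1 | intermediate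
15 | (7bR,8bR)-enone: trans-dihydrobenzofuran whose C4 (C9c) and ring B carbon C10b are bridged by C8c(=O)–C8a H=C7a H (Z), closing the eight-membered ring through C8b | O=C1/C=C\c2c(OC)cc(OC)cc2[C@@H]2c3c1cc(OC)cc3O[C@H]2c1ccc(OC)cc1 | intermediate
16 | 4-methoxyphenylboronic acid | COc1ccc(B(O)O)cc1 | starting material
17 | (7aR,7bR,8bR)-ketone: as 15 with C8a H2 and C7a H(4-methoxyphenyl) | O=C1C[C@H](c2ccc(OC)cc2)c2c(OC)cc(OC)cc2[C@@H]2c3c1cc(OC)cc3O[C@H]2c1ccc(OC)cc1 | intermediate
18 | (E)-2-bromo-4,6-dimethoxybenzaldehyde oxime | COc1cc(Br)c(/C=N/O)c(OC)c1 | intermediate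
19 | 2-bromo-4,6-dimethoxybenzonitrile | COc1cc(Br)c(C#N)c(OC)c1 | intermediate
20 | (7aR,8aR,7bR,8bR)-ketone: as 17 with 2-cyano-3,5-dimethoxyphenyl (ring A) on C8a, trans to the C7a aryl group | N#Cc1c(OC)cc(OC)cc1[C@H]1[C@H](c2ccc(OC)cc2)c2c(OC)cc(OC)cc2[C@@H]2c3c(cc(OC)cc3C1=O)O[C@H]2c1ccc(OC)cc1 | intermediate
21 | tosylhydrazone of 20 at C8c | N#Cc1c(OC)cc(OC)cc1[C@H]1[C@H](c2ccc(OC)cc2)c2c(OC)cc(OC)cc2[C@@H]2c3c(cc(OC)cc3C1=NNS(=O)(=O)c1ccc(C)cc1)O[C@H]2c1ccc(OC)cc1 | intermediate
22 | (7aR,8aR,7bR,8bR)-nitrile: as 20 with C8c as CH2 | N#Cc1c(OC)cc(OC)cc1[C@H]1[C@H](c2ccc(OC)cc2)c2c(OC)cc(OC)cc2[C@@H]2c3c(cc(OC)cc3C1)O[C@H]2c1ccc(OC)cc1 | intermediate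
23 | 4-methoxyphenylmagnesium bromide | COc1ccc([Mg]Br)cc1 | starting material
24 | N–H ketimine: C10a of ring A bears C7c(=NH)(4-methoxyphenyl) | COc1ccc(cc1)C(=N)c1c(OC)cc(OC)cc1[C@H]1[C@H](c2ccc(OC)cc2)c2c(OC)cc(OC)cc2[C@@H]2c3c(cc(OC)cc3C1)O[C@H]2c1ccc(OC)cc1 | intermediate
25 | hydrazone: C7c(=NNH2) in place of the ketimine of 24 | COc1ccc(cc1)C(=NN)c1c(OC)cc(OC)cc1[C@H]1[C@H](c2ccc(OC)cc2)c2c(OC)cc(OC)cc2[C@@H]2c3c(cc(OC)cc3C1)O[C@H]2c1ccc(OC)cc1 | intermediate
26 | diaryldiazomethane at C7c | COc1ccc(cc1)C(=[N+]=[N-])c1c(OC)cc(OC)cc1[C@H]1[C@H](c2ccc(OC)cc2)c2c(OC)cc(OC)cc2[C@@H]2c3c(cc(OC)cc3C1)O[C@H]2c1ccc(OC)cc1 | intermediate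
27 | octa-O-methyl derivative of the target (7aR,8aR,7bR,8bR,7cR,8cS) | COc1ccc([C@@H]2c3c(OC)cc(OC)cc3[C@H]3[C@H](c4ccc(OC)cc4)c4c(OC)cc(OC)cc4[C@@H]4c5c(cc(OC)cc5[C@H]23)O[C@H]4c2ccc(OC)cc2)cc1 | intermediate
28 | target | Oc1ccc([C@@H]2c3c(O)cc(O)cc3[C@H]3[C@H](c4ccc(O)cc4)c4c(O)cc(O)cc4[C@@H]4c5c(cc(O)cc5[C@H]23)O[C@H]4c2ccc(O)cc2)cc1 | target

Total step count: 16 (steps 3 and 11 are branch steps from compound 1).
Longest linear sequence: 14 steps (1, 2, 4–10, 12–16).

Steps most likely to fail

Step 15. Hydride transfer may occur from the wrong C–H bond (the electron-rich C7a methine or the ortho OCH3 group), or from the other diastereotopic hydrogen of C8c, which would give the cis-fused isomer. The fallback sets out from 17 and returns at 27, and still closes the indane last. Ketone 17 is α-arylated with 1-bromo-3,5-dimethoxybenzene (Pd2(dba)3, XPhos, K3PO4) to the α-aryl ketone F1. Van Leusen reductive cyanation (TosMIC, t-BuOK, DME/EtOH) should give the C8c nitrile F2. Intramolecular Houben–Hoesch acylation of ring A (HCl, ZnCl2, then water) closes the indane as the indanone F3, whose C8c should equilibrate by enolisation to the trans ring fusion. Addition of 4-MeOC6H4CeCl2 (from the Grignard reagent and CeCl3) gives the tertiary carbinol F4. Ionic hydrogenation (Et3SiH, BF3·OEt2, −78 °C) should deliver hydride to the C7c cation anti to ring C and give 27.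

Step 9. Intermolecular aldol oligomerisation may outrun the medium-ring closure, or dehydration within the ring may stall. The fallback sets out from 14 and returns at 15. Methylenation of the aldehyde alone (Ph3P=CH2, 1 equiv, −78 °C) gives the styrene F5. α-Methylenation of the methyl ketone (paraformaldehyde, i-Pr2NH·TFA, THF, reflux) gives the aryl vinyl ketone F6. Ring-closing metathesis with the second-generation Grubbs catalyst (toluene, 80 °C, high dilution) should then give 15.

Step 6. Condensation at the tri-ortho-substituted carbonyl may stall, or the acetal may be lost on prolonged heating with the Lewis acid. The fallback sets out from 7 and returns at 9. Thionation with Lawesson's reagent (toluene, 110 °C) gives the thioketone F7, whose far more reactive C=S group should exchange with hydrazine hydrate (EtOH, rt) to give 9.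

Further compounds
F1 | step 15 | (7aR,8aR,7bR,8bR)-C8c ketone with 3,5-dimethoxyphenyl (ring A) on C8a | COc1cc(OC)cc(c1)[C@H]1[C@H](c2ccc(OC)cc2)c2c(OC)cc(OC)cc2[C@@H]2c3c(cc(OC)cc3C1=O)O[C@H]2c1ccc(OC)cc1
F2 | step 15 | C8c carbonitrile from F1 (C8c epimers) | COc1cc(OC)cc(c1)[C@H]1[C@H](c2ccc(OC)cc2)c2c(OC)cc(OC)cc2[C@@H]2c3c(cc(OC)cc3C1C#N)O[C@H]2c1ccc(OC)cc1
F3 | step 15 | trans-fused indanone (C7c ketone bonded to C10a of ring A) | O=C2c3c(OC)cc(OC)cc3[C@H]3[C@H](c4ccc(OC)cc4)c4c(OC)cc(OC)cc4[C@@H]4c5c(cc(OC)cc5[C@H]23)O[C@H]4c2ccc(OC)cc2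
F4 | step 15 | C7c tertiary carbinol from F3 bearing 4-methoxyphenyl (C7c epimers) | COc1ccc(cc1)C2(O)c3c(OC)cc(OC)cc3[C@H]3[C@H](c4ccc(OC)cc4)c4c(OC)cc(OC)cc4[C@@H]4c5c(cc(OC)cc5[C@H]23)O[C@H]4c2ccc(OC)cc2
F5 | step 9 | 1-[(2R,3R)-3-(2-ethenyl-3,5-dimethoxyphenyl)-6-methoxy-2-(4-methoxyphenyl)-2,3-dihydro-1-benzofuran-4-yl]ethanone | COc1cc(OC)c(C=C)c(c1)[C@@H]1c2c(C(C)=O)cc(OC)cc2O[C@H]1c1ccc(OC)cc1
F6 | step 9 | 1-[(2R,3R)-3-(2-ethenyl-3,5-dimethoxyphenyl)-6-methoxy-2-(4-methoxyphenyl)-2,3-dihydro-1-benzofuran-4-yl]prop-2-en-1-one | COc1cc(OC)c(C=C)c(c1)[C@@H]1c2c(C(=O)C=C)cc(OC)cc2O[C@H]1c1ccc(OC)cc1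
F7 | step 6 | thioketone corresponding to 7 | COc1ccc(COc2cc(OC)cc(Br)c2C(=S)c2cc(OC)cc(OC)c2C2OCCO2)cc1
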